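The runs were computed for an exercise.

Start from what cannot change: each product takes one substrate and one coupling partner, so the excess of coupling partner over substrate holds at 0.400 M, apart from the millimolar amounts sitting on the catalyst, and substrate is the limiting reagent. Use this to decide whether teal is worth charging beside ochre and green.

| flask | substrate | coupling partner | free catalyst | remark | time |
|---|---|---|---|---|---|
| delta | 2 M | 2.4 M | 1.5 mM | run made earlier |  |
| zeta | 2 M | 2.4 M | 5 mM | run made earlier |  |
| ochre | 2.0 M | 2.40 M | 2.0 mM |  | 2.0 h |
| green | 2.0 M | 2.40 M | 4.0 mM |  | 2.0 h |
| teal | 2.0 M | 2.40 M | 8.0 mM |  | 2.0 h |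

| run | time / min | product / % |
|---|---|---|
| delta | 25.0 | 3.3 |
| delta | 50.0 | 4.2 |
| delta | 80.0 | 7.4 |
| delta | 90.0 | 11.2 |
| delta | 120 | 13.2 |
| zeta | 10.0 | 3.9 |
| zeta | 30.0 | 10.5 |
| zeta | 60.0 | 21.4 |
| zeta | 80.0 | 26.5 |
| zeta | 120 | 36.4 |

(readings scatter by 1 percentage point)

- amount of product at the end, in percent of the substrate charged for ochre, green, teal, in this order
- the shape of the row from first to last (rises, then falls / falls, then rises / rises all the way / hardly changes / falls all the way)

- the earlier runs were read with a standard deviation of 1 percentage point
- "hardly changes" means that all values lie within two and a half points (for a concentration: within two and a half percent of the largest)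

Assume that the rate goes with the catalyst charged, the remaining substrate and the remaining coupling partner. The balance then leaves a single unknown, and the curve integrates. Let r be the charge ratio of coupling partner to substrate, 1.20, and x the fraction converted. The age of a flask, ln[(r − x)/(r(1 − x))]/(r − 1), is then its time divided by a time constant, and every flask runs along this same curve of x against age.

Take the last zeta reading, 36.4% at 120 min. It gives an age of 0.456, and so the zeta time constant 263 min, which is the time per unit of age at 5 mM. For any other flask, scale it inversely with the catalyst charged.

Test this on delta, whose readings did not go into it. At 1.5 mM and 120 min it predicts 14.3%, and delta read 13.2%, with a scatter of 1 percentage point.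

My reckoning for 2.0 h then gives 18.2% for ochre, 31.2% for green and 48.5% for teal. Going from green to teal adds 17 points, so charge teal, and leave substrate and coupling partner as they are so that the ages stay comparable. Its 8.0 mM lies beyond the 5 mM of zeta, so teal also tests the scaling.

The forecast says 17.6%, 30.3% and 47.4%, rises all the way, each value below mine, and it warns that “saturation or catalyst aggregation could lower it”.

The flasks give 17.2%, 30.6% and 49.3%: rises all the way.

    coupling partner + free catalyst ⇌ catalyst intermediate A (K = 0.468 M⁻¹, k = 20300 M⁻¹ h⁻¹)
    catalyst intermediate A ⇌ catalyst intermediate B (K = 2.95, k = 6760 h⁻¹)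
    substrate + catalyst intermediate B → catalyst intermediate C (k = 99.6 M⁻¹ h⁻¹)
    catalyst intermediate C ⇌ by-product + catalyst intermediate D (K = 1.50 M, k = 29400 h⁻¹)
    catalyst intermediate D → free catalyst + product (k = 612 h⁻¹)
    2 free catalyst ⇌ resting dimer (K = 330 M⁻¹, k = 367 M⁻¹ h⁻¹)

Put the clock back on the runs. Green at 1.00 h has the end age of ochre, and it holds 17.1% against 17.2% for ochre. Teal at 1.00 h has the end age of green, so the zeta time constant gives it 31.2%, and teal holds 30.2%. Two things act together on the teal figure of 49.3%: one part is the backward run from catalyst intermediate B to catalyst intermediate A, without which teal gives 69.8%, and the other is the hour of the reading, since teal holds 98.2% at 20.0 h.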